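**Retrosynthetic overview**

1. The target is read as (5R,8R,9R,10S,13S) with a cis-fused decalin: H-5, CH3-10, CH3-8 and the C9 chain lie on one face (β), AcO-8 and H-9 on the other (α). It is disconnected by O-acetylation, hydroxyl-directed hydrogenation of C9=C11 (sets C9), methyl addition to a C8 ketone (sets C8), and aldol condensation of a regiodefined C8 enol ether with a C11–C15 aldehyde that carries C13 from methyl hydrogen (S)-3-methylglutarate.
2. Rings A and B are closed together by an enantioselective intramolecular Diels–Alder reaction of an acyclic trienal, which forms C5–C10 and C6–C7. The formyl group on C6 is a traceless activator, removed by decarbonylation.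
3. Enabling feature: ring B carries its oxygen on C8, so C7=C8(OSi)–C9=C10 is a 2-silyloxydiene and the adduct is the C8=C9 enol ether. C10 and C5 are the ring-fusion atoms already linked by C1–C4 of ring A (the tether), C4 is quaternary (non-enolisable enal), and the cis H-5/CH3-10 relation is what a (Z)-diene delivers.
4. The trienal comes from 2,2-dimethylpent-4-enal and pent-3-yn-2-one by olefination, B-alkyl Suzuki–Miyaura coupling, silyl dienol ether formation and redox adjustment.
5. Ring order: A and B simultaneously in step 7; C8 is then relayed from the cis-decalin shape (step 14) and C9 from the C8 hydroxyl (step 15).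

Key step: step 7

Remark: positions are numbered as in labdanes (ring A = C1–C5 and C10, ring B = C5–C10, chain C11–C15); β is the face of CH3-10.
Assumption: methyl hydrogen (S)-3-methylglutarate (13) is taken as a purchasable building block, and the facial sense of the catalyst in step 7 is taken from the accepted model for boron-bound s-trans enals (formyl C–H···O contact, one face covered by a phenyl ring).

**Route**

Step 1
Reactants: 1 pent-3-yn-2-one
Product: 2 (Z)-4-iodopent-3-en-2-one
Conditions: NaI (1.5 equiv), AcOH, 25 °C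
Reagents that add atoms: sodium iodide [Na+].[I-]
Why: Conjugate hydroiodination of the ynone (iodide adds to the β-carbon and the allenol is protonated anti to iodine) is a known kinetic route to (Z)-β-iodo enones, which fixes the geometry later needed at C9=C10.

Step 2
Reactants: 3 2,2-dimethylpent-4-enal
Product: 4 ethyl (E)-4,4-dimethylhepta-2,6-dienoate
Conditions: (EtO)2P(O)CH2CO2Et, NaH, THF, 0 °C → rt
Reagents that add atoms: triethyl phosphonoacetate CCOC(=O)CP(=O)(OCC)OCC
Why: Horner–Wadsworth–Emmons olefination of the non-enolisable α-quaternary aldehyde with the stabilised phosphonate anion should give the E-enoate.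

Step 3
Reactants: 4 ethyl (E)-4,4-dimethylhepta-2,6-dienoate; 2 (Z)-4-iodopent-3-en-2-one
Product: 6 ethyl (2E,8Z)-4,4,8-trimethyl-10-oxoundeca-2,8-dienoate, via alkylborane 5 (not isolated)
Conditions: 9-BBN, THF, 0 °C → rt; then 2, PdCl2(dppf) (5 mol %), AsPh3 (5 mol %), aq. K3PO4, DMF, rt
Reagents that add atoms: none
Why: 9-BBN hydroborates only the terminal alkene at its CH2 end, and the B-alkyl Suzuki–Miyaura coupling with the (Z)-β-iodo enone proceeds with retention of alkene geometry, so the C1–C10 bond is made with the tether cis to the acetyl group.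

Step 4
Reactants: 6 ethyl (2E,8Z)-4,4,8-trimethyl-10-oxoundeca-2,8-dienoate
Product: 8 ethyl (2E,8Z)-4,4,8-trimethyl-10-[(triisopropylsilyl)oxy]undeca-2,8,10-trienoate, via lithium dienolate 7 (not isolated)
Conditions: LiN(i-Pr)2 (1.1 equiv), THF, −78 °C; TIPSOTf, −78 → 0 °C
Reagents that add atoms: triisopropylsilyl trifluoromethanesulfonate CC(C)[Si](C(C)C)(C(C)C)OS(=O)(=O)C(F)(F)F
Why: Kinetic deprotonation of the methyl ketone at its CH3 group (the enoate has no acidic hydrogen because C4 is quaternary) followed by O-silylation gives the cross-conjugated 2-silyloxydiene without touching the Z-alkene.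

Step 5
Reactants: 8 ethyl (2E,8Z)-4,4,8-trimethyl-10-[(triisopropylsilyl)oxy]undeca-2,8,10-trienoate
Product: 9 (2E,8Z)-4,4,8-trimethyl-10-[(triisopropylsilyl)oxy]undeca-2,8,10-trien-1-ol
Conditions: i-Bu2AlH (2.5 equiv), CH2Cl2, −78 °C; Rochelle salt work-up
Reagents that add atoms: none
Why: i-Bu2AlH reduces the conjugated ester in 1,2-fashion to the allylic alcohol at low temperature, while the silyl dienol ether is inert to hydride.

Step 6
Reactants: 9 (2E,8Z)-4,4,8-trimethyl-10-[(triisopropylsilyl)oxy]undeca-2,8,10-trien-1-ol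
Product: 10 (2E,8Z)-4,4,8-trimethyl-10-[(triisopropylsilyl)oxy]undeca-2,8,10-trienal
Conditions: activated MnO2 (excess), CH2Cl2, rt
Reagents that add atoms: none
Why: MnO2 oxidises the allylic alcohol selectively to the E-enal under neutral conditions that the acid-sensitive silyl dienol ether tolerates.

Step 7
Reactants: 10 (2E,8Z)-4,4,8-trimethyl-10-[(triisopropylsilyl)oxy]undeca-2,8,10-trienal
Product: 11 (1R,4aS,8aR)-4a,8,8-trimethyl-3-[(triisopropylsilyl)oxy]-1,2,4a,5,6,7,8,8a-octahydronaphthalene-1-carbaldehyde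
Conditions: (S)-3,3-diphenyl-1-(o-tolyl)tetrahydro-1H,3H-pyrrolo[1,2-c][1,3,2]oxazaborole (20 mol %), HNTf2 (18 mol %), CH2Cl2 (0.02 M), −78 → −20 °C
Reagents that add atoms: none
Why: The N-protonated oxazaborolidine binds the formyl oxygen and lowers the enal LUMO, and the tethered 2-silyloxydiene adds across C5=C6 in a concerted, asynchronous intramolecular [4+2] cycloaddition in which C5–C10 bonding runs ahead of C6–C7 bonding. The closest known reaction type is the oxazaborolidinium-catalysed enantioselective intramolecular Diels–Alder reaction of trienals, supported by the Diels–Alder chemistry of 4,4-disubstituted 2-silyloxydienes and the cis-selective cyclisation of (Z)-dienes. Ring B closes as the new cyclohexene of the [4+2] event, and ring A closes at the same time around the four-carbon tether C1–C4 in the fused (type 1) mode, C5–C10 being the shared bond. The cis relation of H-5 and CH3-10 is controlled by the Z geometry of the alkene that becomes C9=C10, which places the tether inside the diene so that only the tether-exo, formyl-endo transition state can be reached, while the E-enal puts the formyl group at C6 trans to C4 (a centre erased in step 8). The absolute configuration at C5 and C10 is set by the (S)-catalyst, which covers one face of the s-trans enal with a phenyl ring and leaves the Re face at C6 and C5 open. The step needs the fused mode over a bridged Mukaiyama–Michael mode, secured by the short tether that would make attack of C7 on C5 a nine-membered closure, and it needs an enal that cannot enolise, secured by the quaternary C4.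

Step 8
Reactants: 11 (1R,4aS,8aR)-4a,8,8-trimethyl-3-[(triisopropylsilyl)oxy]-1,2,4a,5,6,7,8,8a-octahydronaphthalene-1-carbaldehyde
Product: 12 triisopropyl{[(4aR,8aS)-5,5,8a-trimethyl-3,4,4a,5,6,7,8,8a-octahydronaphthalen-2-yl]oxy}silane
Conditions: RhCl(PPh3)3 (1.1 equiv), toluene, 110 °C
Reagents that add atoms: none
Why: Rhodium-mediated aldehyde decarbonylation (Tsuji–Wilkinson reaction: formyl C–H insertion, CO extrusion, C–H reductive elimination) removes the activating group and leaves C6 as CH2 under neutral conditions that spare the silyl enol ether.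

Step 9
Reactants: 13 methyl hydrogen (S)-3-methylglutarate
Product: 14 methyl (3S)-5-hydroxy-3-methylpentanoate
Conditions: BH3·SMe2 (1.1 equiv), THF, 0 °C → rt; MeOH then water
Reagents that add atoms: none
Why: Borane reduces the carboxylic acid much faster than the methyl ester, and the stereocentre, which is not α to a carbonyl group, is untouched.

Step 10
Reactants: 14 methyl (3S)-5-hydroxy-3-methylpentanoate
Product: 15 methyl (3S)-3-methyl-5-oxopentanoate
Conditions: TEMPO (10 mol %), PhI(OAc)2 (1.1 equiv), CH2Cl2, rt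
Reagents that add atoms: none
Why: The nitroxyl-catalysed oxidation stops at the aldehyde and cannot epimerise the β-stereocentre.

Step 11
Reactants: 12 triisopropyl{[(4aR,8aS)-5,5,8a-trimethyl-3,4,4a,5,6,7,8,8a-octahydronaphthalen-2-yl]oxy}silane; 15 methyl (3S)-3-methyl-5-oxopentanoate
Product: 16 methyl (3S)-5-hydroxy-3-methyl-5-[(4aR,8aS)-5,5,8a-trimethyl-2-oxodecahydronaphthalen-1-yl]pentanoate
Conditions: BF3·OEt2 (1.2 equiv), CH2Cl2, −78 °C; aq. NaHCO3
Reagents that add atoms: none
Why: In this Mukaiyama aldol addition the regiodefined enol ether from the cycloaddition reacts only at C9 with the activated aldehyde, placing the C11–C15 chain on the hindered α-carbon that ketone enolate chemistry would not reach; the two new centres (C9 and C11) are left uncontrolled because both are removed in step 12.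

Step 12
Reactants: 16 methyl (3S)-5-hydroxy-3-methyl-5-[(4aR,8aS)-5,5,8a-trimethyl-2-oxodecahydronaphthalen-1-yl]pentanoate
Product: 18 methyl (3S,5Z)-3-methyl-5-[(4aR,8aS)-5,5,8a-trimethyl-2-oxooctahydronaphthalen-1(2H)-ylidene]pentanoate, via mesylate 17 (not isolated)
Conditions: MsCl (1.5 equiv), Et3N, CH2Cl2, 0 °C; then DBU (3 equiv), rt
Reagents that add atoms: none
Why: Mesylation of the aldol and E1cB elimination through the C9 enolate give the exocyclic enone, for which only C11 can eliminate because C10 is quaternary, and the chain is expected syn to the carbonyl group to avoid allylic strain with C10.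

Step 13
Reactants: 18 methyl (3S,5Z)-3-methyl-5-[(4aR,8aS)-5,5,8a-trimethyl-2-oxooctahydronaphthalen-1(2H)-ylidene]pentanoate
Product: 19 (3S,5Z)-3-methyl-5-[(4aR,8aS)-5,5,8a-trimethyl-2-oxooctahydronaphthalen-1(2H)-ylidene]pentanoic acid
Conditions: LiOH·H2O (3 equiv), THF/H2O, 0 °C → rt; 1 M HCl to pH 3
Reagents that add atoms: lithium hydroxide [Li+].[OH-]
Why: Saponification of the unhindered methyl ester at low temperature turns the ester into a carboxylate, which serves as its own protecting group in step 14.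

Step 14
Reactants: 19 (3S,5Z)-3-methyl-5-[(4aR,8aS)-5,5,8a-trimethyl-2-oxooctahydronaphthalen-1(2H)-ylidene]pentanoic acid
Product: 21 (3S,5Z)-5-[(2R,4aR,8aS)-2-hydroxy-2,5,5,8a-tetramethyloctahydronaphthalen-1(2H)-ylidene]-3-methylpentanoic acid, via bromomagnesium carboxylate 20 (not isolated)
Conditions: anhydrous CeCl3 (3 equiv), MeMgBr (4 equiv), THF, −78 → 0 °C; aq. NH4Cl
Reagents that add atoms: methylmagnesium bromide C[Mg]Br
Why: CeCl3-promoted Grignard 1,2-addition to the enone carbonyl (the carboxylate is inert) should occur from the β face along the equatorial direction, because in the favoured chair–chair conformer, which keeps the quaternary C4 equatorial on ring B, the α-axial approach to C8 is blocked by the syn-axial C1 methylene, giving 8β-CH3 and 8α-OH.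

Step 15
Reactants: 21 (3S,5Z)-5-[(2R,4aR,8aS)-2-hydroxy-2,5,5,8a-tetramethyloctahydronaphthalen-1(2H)-ylidene]-3-methylpentanoic acid
Product: 22 (3S)-5-[(1R,2R,4aR,8aS)-2-hydroxy-2,5,5,8a-tetramethyldecahydronaphthalen-1-yl]-3-methylpentanoic acid
Conditions: [Ir(cod)(PCy3)(py)]PF6 (10 mol %), H2 (1–4 atm), CH2Cl2, 0 °C → rt
Reagents that add atoms: none
Why: In this hydroxyl-directed homogeneous hydrogenation the cationic iridium centre binds the axial 8α-hydroxyl and delivers H2 to the α face of the C9=C11 alkene, which sets 9α-H (chain β, cis to CH3-10) against the steric bias of an undirected reduction.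

Step 16
Reactants: 22 (3S)-5-[(1R,2R,4aR,8aS)-2-hydroxy-2,5,5,8a-tetramethyldecahydronaphthalen-1-yl]-3-methylpentanoic acid
Product: 25 (3S)-5-[(1R,2R,4aR,8aS)-2-acetoxy-2,5,5,8a-tetramethyldecahydronaphthalen-1-yl]-3-methylpentanoic acid, via dipotassium salt 23 (not isolated), via mixed anhydride 24 (not isolated)
Conditions: KN(SiMe3)2 (2.2 equiv), THF, −78 °C; Ac2O (3 equiv), −78 → 0 °C; then aq. NaHCO3/THF, rt; acidify to pH 4
Reagents that add atoms: acetic anhydride CC(=O)OC(C)=O; water O
Why: O-Acylation of the potassium alkoxide overcomes the low reactivity of the hindered tertiary alcohol, and the mixed anhydride formed at the carboxylate is hydrolysed selectively on mild aqueous work-up, leaving the tertiary acetate.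

**Compound list**

1 | pent-3-yn-2-one | CC#CC(C)=O | starting material
2 | (Z)-4-iodopent-3-en-2-one | CC(=O)/C=C(/C)I | intermediate
3 | 2,2-dimethylpent-4-enal | C=CCC(C)(C)C=O | starting material
4 | ethyl (E)-4,4-dimethylhepta-2,6-dienoate | CCOC(=O)/C=C/C(C)(C)CC=C | intermediate
5 | ethyl (E)-7-(9-borabicyclo[3.3.1]nonan-9-yl)-4,4-dimethylhept-2-enoate (not isolated) | CCOC(=O)/C=C/C(C)(C)CCCB1C2CCCC1CCC2 | intermediate
6 | ethyl (2E,8Z)-4,4,8-trimethyl-10-oxoundeca-2,8-dienoate | CCOC(=O)/C=C/C(C)(C)CCC/C(C)=C\C(C)=O | intermediate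
7 | lithium cross-conjugated dienolate of 6 (not isolated) | CCOC(=O)/C=C/C(C)(C)CCC/C(C)=C\C(=C)[O-].[Li+] | intermediate
8 | ethyl (2E,8Z)-4,4,8-trimethyl-10-[(triisopropylsilyl)oxy]undeca-2,8,10-trienoate | CCOC(=O)/C=C/C(C)(C)CCC/C(C)=C\C(=C)O[Si](C(C)C)(C(C)C)C(C)C | intermediate
9 | (2E,8Z)-4,4,8-trimethyl-10-[(triisopropylsilyl)oxy]undeca-2,8,10-trien-1-ol | OC/C=C/C(C)(C)CCC/C(C)=C\C(=C)O[Si](C(C)C)(C(C)C)C(C)C | intermediate
10 | (2E,8Z)-4,4,8-trimethyl-10-[(triisopropylsilyl)oxy]undeca-2,8,10-trienal | O=C/C=C/C(C)(C)CCC/C(C)=C\C(=C)O[Si](C(C)C)(C(C)C)C(C)C | intermediate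
11 | (1R,4aS,8aR)-4a,8,8-trimethyl-3-[(triisopropylsilyl)oxy]-1,2,4a,5,6,7,8,8a-octahydronaphthalene-1-carbaldehyde (cis-fused; 5β-H, 10β-CH3, 6β-CHO, C8=C9 enol ether) | CC(C)[Si](C(C)C)(C(C)C)OC1=C[C@@]2(C)CCCC(C)(C)[C@H]2[C@H](C=O)C1 | intermediate
12 | triisopropyl{[(4aR,8aS)-5,5,8a-trimethyl-3,4,4a,5,6,7,8,8a-octahydronaphthalen-2-yl]oxy}silane (cis-fused; C8=C9 enol ether) | CC(C)[Si](C(C)C)(C(C)C)OC1=C[C@@]2(C)CCCC(C)(C)[C@H]2CC1 | intermediate
13 | methyl hydrogen (S)-3-methylglutarate | OC(=O)C[C@H](C)CC(=O)OC | starting material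
14 | methyl (3S)-5-hydroxy-3-methylpentanoate | OCC[C@H](C)CC(=O)OC | intermediate
15 | methyl (3S)-3-methyl-5-oxopentanoate | O=CC[C@H](C)CC(=O)OC | intermediate
16 | methyl (3S)-5-hydroxy-3-methyl-5-[(4aR,8aS)-5,5,8a-trimethyl-2-oxodecahydronaphthalen-1-yl]pentanoate (epimers at C9 and C11) | O=C1CC[C@@H]2C(C)(C)CCC[C@]2(C)C1C(O)C[C@H](C)CC(=O)OC | intermediate
17 | C11 methanesulfonate of 16 (not isolated) | O=C1CC[C@@H]2C(C)(C)CCC[C@]2(C)C1C(OS(C)(=O)=O)C[C@H](C)CC(=O)OC | intermediate
18 | methyl (3S,5Z)-3-methyl-5-[(4aR,8aS)-5,5,8a-trimethyl-2-oxooctahydronaphthalen-1(2H)-ylidene]pentanoate | O=C1CC[C@@H]2C(C)(C)CCC[C@]2(C)/C1=C/C[C@H](C)CC(=O)OC | intermediate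
19 | (3S,5Z)-3-methyl-5-[(4aR,8aS)-5,5,8a-trimethyl-2-oxooctahydronaphthalen-1(2H)-ylidene]pentanoic acid | O=C1CC[C@@H]2C(C)(C)CCC[C@]2(C)/C1=C/C[C@H](C)CC(=O)O | intermediate
20 | bromomagnesium carboxylate of 19 (not isolated) | O=C1CC[C@@H]2C(C)(C)CCC[C@]2(C)/C1=C/C[C@H](C)CC(=O)[O-].[Mg+2].[Br-] | intermediate
21 | (3S,5Z)-5-[(2R,4aR,8aS)-2-hydroxy-2,5,5,8a-tetramethyloctahydronaphthalen-1(2H)-ylidene]-3-methylpentanoic acid (8α-OH, 8β-CH3) | O[C@]1(C)CC[C@@H]2C(C)(C)CCC[C@]2(C)/C1=C/C[C@H](C)CC(=O)O | intermediate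
22 | (3S)-5-[(1R,2R,4aR,8aS)-2-hydroxy-2,5,5,8a-tetramethyldecahydronaphthalen-1-yl]-3-methylpentanoic acid | O[C@]1(C)CC[C@@H]2C(C)(C)CCC[C@]2(C)[C@H]1CC[C@H](C)CC(=O)O | intermediate
23 | dipotassium alkoxide carboxylate of 22 (not isolated) | [O-][C@]1(C)CC[C@@H]2C(C)(C)CCC[C@]2(C)[C@H]1CC[C@H](C)CC(=O)[O-].[K+].[K+] | intermediate
24 | acetic mixed anhydride of 25 (not isolated) | CC(=O)O[C@]1(C)CC[C@@H]2C(C)(C)CCC[C@]2(C)[C@H]1CC[C@H](C)CC(=O)OC(C)=O | intermediate
25 | (3S)-5-[(1R,2R,4aR,8aS)-2-acetoxy-2,5,5,8a-tetramethyldecahydronaphthalen-1-yl]-3-methylpentanoic acid (CNP0470037.1) | CC(=O)O[C@]1(C)CC[C@@H]2C(C)(C)CCC[C@]2(C)[C@H]1CC[C@H](C)CC(=O)O | target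

**Step count**

Total steps: 16. Longest linear sequence: 13 (steps 2–8 and 11–16).

**Steps most likely to fail, with fallbacks**

Step 7. The hindered (Z)-diene and the β-quaternary enal may combine too slowly under the chiral Lewis acid. Protodesilylation of the dienol ether or intermolecular Mukaiyama-type oligomerisation could then compete, and enantiofacial control could erode. The fallback replaces catalyst control by a stoichiometric auxiliary and a stronger stoichiometric Lewis acid; it sets out from 6 and comes back at 11.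
- Ester 6 is saponified (LiOH, THF/H2O) to (2E,8Z)-4,4,8-trimethyl-10-oxoundeca-2,8-dienoic acid F1.
- F1 is converted through its pivalic mixed anhydride (t-BuCOCl, Et3N) with lithiated (R)-4-benzyl-2-oxazolidinone into the imide (R)-4-benzyl-3-[(2E,8Z)-4,4,8-trimethyl-10-oxoundeca-2,8-dienoyl]oxazolidin-2-one F2.
- Soft enolisation (TIPSOTf, Et3N, CH2Cl2, 0 °C) gives the silyl dienol ether imide F3.
- Me2AlCl (1.4 equiv, CH2Cl2, −30 °C) promotes the intramolecular Diels–Alder reaction of the chelated s-cis imide. The diene should add to the face opposite the benzyl group, which is the same Re face at C6, and the Z-diene again enforces cis fusion, giving the imide cycloadduct F4.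
- LiBH4 (THF/MeOH) removes the auxiliary reductively to the 6β-hydroxymethyl compound F5.
- TEMPO/PhI(OAc)2 oxidation returns aldehyde 11.

Step 15. The crowded C9=C11 alkene, flanked by two quaternary carbons, may fail to bind the metal, or the tertiary allylic alcohol may ionise on the acidic metal hydride. The fallback sets C9 by forming the C9–C11 bond from the β face instead of delivering hydrogen from the α face; it sets out from 12 and 14 and comes back at 22.
- Alcohol 14 is converted (I2, PPh3, imidazole) into methyl (3R)-5-iodo-3-methylpentanoate F6.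
- Fluoride-promoted regiospecific alkylation of enol ether 12 with F6 ((Me2N)3S+ Me3SiF2−, THF, −78 → 0 °C) should give methyl (3S)-3-methyl-5-[(1R,4aR,8aS)-5,5,8a-trimethyl-2-oxodecahydronaphthalen-1-yl]pentanoate F7. The C8–C9 enolate is attacked axially, anti to the axial C1 and on the convex β face, and C9–H is not equilibrated afterwards.
- Neutral ester cleavage (Me3SnOH, 1,2-dichloroethane, 70 °C) gives the keto acid F8 without epimerisation at C9.
- CeCl3/MeMgBr addition, again from the β equatorial direction because the syn-axial C1 blocks the α face, returns hydroxy acid 22.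

Step 11. Carbon–carbon bond formation at the neopentyl enol carbon C9 may be slow, so that protodesilylation of 12 or retro-aldol cleavage of the aldolate takes over. The fallback uses an oxocarbenium electrophile and an irreversible ether-forming addition; it sets out from 12 and 15 and comes back at 18.
- Aldehyde 15 is converted (HC(OMe)3, MeOH, cat. TsOH) into methyl (3S)-5,5-dimethoxy-3-methylpentanoate F9.
- Catalytic Me3SiOTf (CH2Cl2, −78 °C) couples 12 with F9 to the β-methoxy ketone methyl (3S)-5-methoxy-3-methyl-5-[(4aR,8aS)-5,5,8a-trimethyl-2-oxodecahydronaphthalen-1-yl]pentanoate F10, which cannot revert.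
- DBU (or KOt-Bu) eliminates methanol by the E1cB path to enone 18.

**Further compounds**

F1 | step 7 | (2E,8Z)-4,4,8-trimethyl-10-oxoundeca-2,8-dienoic acid | OC(=O)/C=C/C(C)(C)CCC/C(C)=C\C(C)=O
F2 | step 7 | (R)-4-benzyl-3-[(2E,8Z)-4,4,8-trimethyl-10-oxoundeca-2,8-dienoyl]oxazolidin-2-one | O=C1OC[C@@H](Cc2ccccc2)N1C(=O)/C=C/C(C)(C)CCC/C(C)=C\C(C)=O
F3 | step 7 | (R)-4-benzyl-3-{(2E,8Z)-4,4,8-trimethyl-10-[(triisopropylsilyl)oxy]undeca-2,8,10-trienoyl}oxazolidin-2-one | O=C1OC[C@@H](Cc2ccccc2)N1C(=O)/C=C/C(C)(C)CCC/C(C)=C\C(=C)O[Si](C(C)C)(C(C)C)C(C)C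
F4 | step 7 | (R)-4-benzyl-3-{[(1R,4aS,8aR)-4a,8,8-trimethyl-3-[(triisopropylsilyl)oxy]-1,2,4a,5,6,7,8,8a-octahydronaphthalen-1-yl]carbonyl}oxazolidin-2-one | CC(C)[Si](C(C)C)(C(C)C)OC1=C[C@@]2(C)CCCC(C)(C)[C@H]2[C@H](C(=O)N2C(=O)OC[C@H]2Cc2ccccc2)C1
F5 | step 7 | [(1R,4aS,8aR)-4a,8,8-trimethyl-3-[(triisopropylsilyl)oxy]-1,2,4a,5,6,7,8,8a-octahydronaphthalen-1-yl]methanol | CC(C)[Si](C(C)C)(C(C)C)OC1=C[C@@]2(C)CCCC(C)(C)[C@H]2[C@H](CO)C1
F6 | step 15 | methyl (3R)-5-iodo-3-methylpentanoate | ICC[C@H](C)CC(=O)OC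
F7 | step 15 | methyl (3S)-3-methyl-5-[(1R,4aR,8aS)-5,5,8a-trimethyl-2-oxodecahydronaphthalen-1-yl]pentanoate | O=C1CC[C@@H]2C(C)(C)CCC[C@]2(C)[C@H]1CC[C@H](C)CC(=O)OC
F8 | step 15 | (3S)-3-methyl-5-[(1R,4aR,8aS)-5,5,8a-trimethyl-2-oxodecahydronaphthalen-1-yl]pentanoic acid | O=C1CC[C@@H]2C(C)(C)CCC[C@]2(C)[C@H]1CC[C@H](C)CC(=O)O
F9 | step 11 | methyl (3S)-5,5-dimethoxy-3-methylpentanoate | COC(OC)C[C@H](C)CC(=O)OC
F10 | step 11 | methyl (3S)-5-methoxy-3-methyl-5-[(4aR,8aS)-5,5,8a-trimethyl-2-oxodecahydronaphthalen-1-yl]pentanoate | O=C1CC[C@@H]2C(C)(C)CCC[C@]2(C)C1C(OC)C[C@H](C)CC(=O)OC
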